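**Retrosynthetic overview**
1. The target comes from an all-trans aryltetralin lactone by LiAlH4 opening and O-debenzylation, with no C–C change.
2. The carbocycle (second ring formed) comes from an intramolecular Friedel–Crafts closure of C1–C8a. The closure is para to the ring oxygen that ends as the free OH, and the precursor is a benzylic carbinol.
3. The key C1–C2 bond comes from an intermolecular aldol addition of the lithium enolate of (R)-β-(3-benzyloxy-4-methoxybenzyl)-γ-butyrolactone to O-benzylvanillin.
4. The butyrolactone (first ring formed, carries C3) comes from Evans alkylation of an isovanillin-derived dihydrocinnamoyl oxazolidinone with tert-butyl bromoacetate, then acid → alcohol → lactonisation.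
5. Ring order: γ-lactone, then tetralin ring, then the lactone is opened to the diol.

Assumption: the SMILES is taken literally. On the fused ring, OMe is para to the CH2-bearing carbon and OH is para to the carbon bearing C1. This is the 6-OH/7-OMe regioisomer of isolariciresinol, (1S,2R,3R), all-trans. The fused ring is therefore built from isovanillin and the pendant ring from vanillin.

**Step 1**
Reactants: 1 isovanillin (3-hydroxy-4-methoxybenzaldehyde); 2 malonic acid
Product: 3 (E)-3-(3-hydroxy-4-methoxyphenyl)prop-2-enoic acid (isoferulic acid)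
Conditions: malonic acid (2 equiv), pyridine, cat. piperidine, 90 °C; then aq. HCl
Reagents that add atoms: malonic acid (2), OC(=O)CC(=O)O
Why: The Knoevenagel–Doebner condensation with in situ decarboxylation gives (E)-cinnamic acids reliably and tolerates the free phenol, as in vanillin → ferulic acid.

**Step 2**
Reactants: 3 isoferulic acid
Product: 4 3-(3-hydroxy-4-methoxyphenyl)propanoic acid
Conditions: H2 (1 atm), 10% Pd/C, MeOH, rt
Reagents that add atoms: none
Why: Catalytic hydrogenation of the conjugated alkene is run before any benzyl group is present, so nothing else in the molecule can be reduced.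

**Step 3**
Reactants: 4 3-(3-hydroxy-4-methoxyphenyl)propanoic acid; 5 benzyl bromide
Product: 6 benzyl 3-[3-(benzyloxy)-4-methoxyphenyl]propanoate
Conditions: BnBr (2.3 equiv), K2CO3 (3 equiv), DMF, 60 °C
Reagents that add atoms: benzyl bromide (5), BrCc1ccccc1
Why: Williamson etherification of the phenoxide and SN2 esterification of the carboxylate both go to completion with a reactive benzylic halide.

**Step 4**
Reactants: 6 benzyl 3-[3-(benzyloxy)-4-methoxyphenyl]propanoate
Product: 7 3-[3-(benzyloxy)-4-methoxyphenyl]propanoic acid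
Conditions: 2 M aq. NaOH, THF/MeOH, 40 °C; then 1 M HCl
Reagents that add atoms: sodium hydroxide, [Na+].[OH-]
Why: Saponification (BAc2) cleaves only the ester, because the aryl benzyl and methyl ethers are inert to hydroxide.

**Step 5**
Reactants: 7 3-[3-(benzyloxy)-4-methoxyphenyl]propanoic acid; 8 (S)-4-benzyloxazolidin-2-one
Product: 10 (S)-4-benzyl-3-{3-[3-(benzyloxy)-4-methoxyphenyl]propanoyl}oxazolidin-2-one, via mixed pivalic anhydride 9 (not isolated)
Conditions: PivCl, Et3N (2.5 equiv), THF, −20 °C; then 8, LiCl, −20 °C → rt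
Reagents that add atoms: (S)-4-benzyloxazolidin-2-one (8), O=C1N[C@@H](Cc2ccccc2)CO1; pivaloyl chloride, CC(C)(C)C(=O)Cl (atoms only in intermediate 9)
Why: In this mixed-anhydride N-acylation the oxazolidinone attacks the unhindered acyl carbon rather than the pivaloyl carbon, and the auxiliary stereocentre is untouched.

**Step 6**
Reactants: 10 N-acyl oxazolidinone; 11 tert-butyl bromoacetate
Product: 13 tert-butyl (3R)-3-[3-(benzyloxy)-4-methoxybenzyl]-4-[(4S)-4-benzyl-2-oxooxazolidin-3-yl]-4-oxobutanoate, via sodium (Z)-enolate 12 (not isolated)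
Conditions: NaHMDS (1.1 equiv), THF, −78 °C; BrCH2CO2t-Bu (2 equiv), −78 → −40 °C; chromatography or crystallisation
Reagents that add atoms: tert-butyl bromoacetate (11), CC(C)(C)OC(=O)CBr; NaHMDS, C[Si](C)(C)[N-][Si](C)(C)C.[Na+] (Na only in intermediate 12)
Why: In this Evans asymmetric alkylation the chelated (Z)-enolate is alkylated on the face opposite the 4-benzyl group, which sets the (R) centre (future C3) with dr ≥ 95:5, and the minor isomer is separable.

**Step 7**
Reactants: 13 alkylated imide
Product: 15 (2R)-2-[3-(benzyloxy)-4-methoxybenzyl]-4-tert-butoxy-4-oxobutanoic acid, via peroxy acid 14 (not isolated)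
Conditions: LiOH (2 equiv), 30% H2O2 (4 equiv), THF/H2O 3:1, 0 °C; aq. Na2SO3; then 1 M HCl to pH 3
Reagents that add atoms: hydrogen peroxide, OO
Why: LiOOH cleavage of the Evans auxiliary attacks the exocyclic carbonyl selectively and without α-epimerisation, while the hindered tert-butyl ester survives.

**Step 8**
Reactants: 15 succinic half-ester
Product: 16 tert-butyl (3R)-4-[3-(benzyloxy)-4-methoxyphenyl]-3-(hydroxymethyl)butanoate
Conditions: BH3·THF (1.5 equiv), THF, 0 °C → rt; then H2O
Reagents that add atoms: none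
Why: Borane reduction is chemoselective because it reduces the free acid through an acyloxyborane much faster than the tert-butyl ester, and the stereocentre is not involved.

**Step 9**
Reactants: 16 hydroxy ester
Product: 17 (4R)-4-[3-(benzyloxy)-4-methoxybenzyl]dihydrofuran-2(3H)-one
Conditions: p-TsOH·H2O (10 mol %), toluene, 80 °C
Reagents that add atoms: none
Why: Acid-catalysed lactonisation (intramolecular transesterification) to the five-membered ring is strongly favoured and leaves the (R) centre and the aryl benzyl ether intact.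

**Step 10**
Reactants: 18 vanillin; 5 benzyl bromide
Product: 19 4-(benzyloxy)-3-methoxybenzaldehyde
Conditions: BnBr (1.1 equiv), K2CO3, DMF, rt → 50 °C
Reagents that add atoms: benzyl bromide (5), BrCc1ccccc1
Why: This is a routine, near-quantitative Williamson ether synthesis on an acidic phenol.

**Step 11** (key C–C bond)
Reactants: 17 (R)-lactone; 19 4-(benzyloxy)-3-methoxybenzaldehyde
Product: 21 (3S,4R)-3-{[4-(benzyloxy)-3-methoxyphenyl](hydroxy)methyl}-4-[3-(benzyloxy)-4-methoxybenzyl]dihydrofuran-2(3H)-one (mixture of carbinol epimers), via lithium enolate 20 (not isolated)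
Conditions: LiHMDS (1.1 equiv), THF, −78 °C, 1 h; 19 in THF, −78 °C, 2 h; AcOH quench at −78 °C
Reagents that add atoms: 4-(benzyloxy)-3-methoxybenzaldehyde (19), COc1cc(C=O)ccc1OCc1ccccc1; LiHMDS, C[Si](C)(C)[N-][Si](C)(C)C.[Li+] (Li only in intermediate 20)
Why: In this intermolecular aldol addition the lactone enolate is attacked anti to the C4 benzyl group, which sets the 3,4-trans relationship (future C2), and the carbinol epimers need no separation because both converge in the next step.

**Step 12**
Reactants: 21 aldol adduct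
Product: 23 (3aR,9S,9aR)-6-(benzyloxy)-9-[4-(benzyloxy)-3-methoxyphenyl]-7-methoxy-3a,4,9,9a-tetrahydronaphtho[2,3-c]furan-1(3H)-one, via benzylic cation 22 (not isolated)
Conditions: TFA (10 equiv), CH2Cl2, 0 °C → rt, 1–2 h
Reagents that add atoms: none
Why: In this intramolecular Friedel–Crafts alkylation both epimers ionise to the same p-alkoxybenzyl cation, the neighbouring ring attacks at the free position para to its OBn group, and a chair-like closure with the pendant aryl pseudo-equatorial sets C9 as S (1,2-trans, all-trans).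

**Step 13**
Reactants: 23 aryltetralin lactone
Product: 24 {(1S,2R,3R)-6-(benzyloxy)-1-[4-(benzyloxy)-3-methoxyphenyl]-7-methoxy-1,2,3,4-tetrahydronaphthalene-2,3-diyl}dimethanol
Conditions: LiAlH4 (2.5 equiv), THF, 0 °C → rt; Fieser work-up
Reagents that add atoms: none
Why: LiAlH4 reduction of the lactone to the 1,4-diol is faster than enolisation, so the α-centre is not epimerised and the ethers are inert.

**Step 14**
Reactants: 24 di-O-benzyl diol
Product: 25 (5S,6R,7R)-5-(4-hydroxy-3-methoxyphenyl)-6,7-bis(hydroxymethyl)-3-methoxy-5,6,7,8-tetrahydronaphthalen-2-ol (target)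
Conditions: H2 (1 atm), 10% Pd/C, MeOH/EtOAc 1:1, rt
Reagents that add atoms: none
Why: Catalytic hydrogenolysis removes both O-benzyl groups, while the diarylmethine C–H, the primary alcohols and the three stereocentres carry no cleavable benzylic heteroatom bond.

**Compound list**
1 | isovanillin | COc1ccc(C=O)cc1O | starting material
2 | malonic acid | OC(=O)CC(=O)O | starting material
3 | (E)-3-(3-hydroxy-4-methoxyphenyl)prop-2-enoic acid | COc1ccc(/C=C/C(=O)O)cc1O | intermediate
4 | 3-(3-hydroxy-4-methoxyphenyl)propanoic acid | COc1ccc(CCC(=O)O)cc1O | intermediate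
5 | benzyl bromide | BrCc1ccccc1 | starting material
6 | benzyl 3-[3-(benzyloxy)-4-methoxyphenyl]propanoate | COc1ccc(CCC(=O)OCc2ccccc2)cc1OCc1ccccc1 | intermediate
7 | 3-[3-(benzyloxy)-4-methoxyphenyl]propanoic acid | COc1ccc(CCC(=O)O)cc1OCc1ccccc1 | intermediate
8 | (S)-4-benzyloxazolidin-2-one | O=C1N[C@@H](Cc2ccccc2)CO1 | starting material
9 | mixed pivalic anhydride of 7 (not isolated) | COc1ccc(CCC(=O)OC(=O)C(C)(C)C)cc1OCc1ccccc1 | intermediate
10 | (S)-4-benzyl-3-{3-[3-(benzyloxy)-4-methoxyphenyl]propanoyl}oxazolidin-2-one | COc1ccc(CCC(=O)N2[C@@H](Cc3ccccc3)COC2=O)cc1OCc1ccccc1 | intermediate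
11 | tert-butyl bromoacetate | CC(C)(C)OC(=O)CBr | starting material
12 | sodium (Z)-enolate of 10 (not isolated) | [Na+].[O-]/C(=C\Cc1ccc(OC)c(OCc2ccccc2)c1)N1[C@@H](Cc2ccccc2)COC1=O | intermediate
13 | tert-butyl (3R)-3-[3-(benzyloxy)-4-methoxybenzyl]-4-[(4S)-4-benzyl-2-oxooxazolidin-3-yl]-4-oxobutanoate | COc1ccc(C[C@H](CC(=O)OC(C)(C)C)C(=O)N2[C@@H](Cc3ccccc3)COC2=O)cc1OCc1ccccc1 | intermediate
14 | (2R)-peroxy acid from 13 (not isolated) | COc1ccc(C[C@H](CC(=O)OC(C)(C)C)C(=O)OO)cc1OCc1ccccc1 | intermediate
15 | (2R)-2-[3-(benzyloxy)-4-methoxybenzyl]-4-tert-butoxy-4-oxobutanoic acid | COc1ccc(C[C@H](CC(=O)OC(C)(C)C)C(=O)O)cc1OCc1ccccc1 | intermediate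
16 | tert-butyl (3R)-4-[3-(benzyloxy)-4-methoxyphenyl]-3-(hydroxymethyl)butanoate | COc1ccc(C[C@H](CC(=O)OC(C)(C)C)CO)cc1OCc1ccccc1 | intermediate
17 | (4R)-4-[3-(benzyloxy)-4-methoxybenzyl]dihydrofuran-2(3H)-one | O=C1C[C@@H](Cc2ccc(OC)c(OCc3ccccc3)c2)CO1 | intermediate
18 | vanillin | COc1cc(C=O)ccc1O | starting material
19 | 4-(benzyloxy)-3-methoxybenzaldehyde | COc1cc(C=O)ccc1OCc1ccccc1 | intermediate
20 | lithium enolate of 17 (not isolated) | [Li+].[O-]C1=C[C@@H](Cc2ccc(OC)c(OCc3ccccc3)c2)CO1 | intermediate
21 | (3S,4R)-aldol adduct, carbinol epimers | O=C1OC[C@H](Cc2ccc(OC)c(OCc3ccccc3)c2)[C@H]1C(O)c1ccc(OCc2ccccc2)c(OC)c1 | intermediate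
22 | p-benzyloxybenzylic cation from 21 (not isolated) | O=C1OC[C@H](Cc2ccc(OC)c(OCc3ccccc3)c2)[C@H]1[CH+]c1ccc(OCc2ccccc2)c(OC)c1 | intermediate
23 | (3aR,9S,9aR)-6-(benzyloxy)-9-[4-(benzyloxy)-3-methoxyphenyl]-7-methoxy-3a,4,9,9a-tetrahydronaphtho[2,3-c]furan-1(3H)-one | COc1cc([C@H]2c3cc(OC)c(OCc5ccccc5)cc3C[C@H]4COC(=O)[C@H]24)ccc1OCc1ccccc1 | intermediate
24 | (1S,2R,3R)-di-O-benzyl diol | COc1cc([C@H]2c3cc(OC)c(OCc4ccccc4)cc3C[C@@H](CO)[C@@H]2CO)ccc1OCc1ccccc1 | intermediate
25 | (5S,6R,7R)-5-(4-hydroxy-3-methoxyphenyl)-6,7-bis(hydroxymethyl)-3-methoxy-5,6,7,8-tetrahydronaphthalen-2-ol | COc1cc([C@H]2c3cc(OC)c(O)cc3C[C@@H](CO)[C@@H]2CO)ccc1O | target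

**Total step count:** 14.
**Longest linear sequence:** 13 (steps 1–9 and 11–14). Step 10 is a one-step side branch.

**Three steps most likely to fail**

**Step 6** (Evans alkylation).
- Risks: incomplete conversion, decomposition of the sodium enolate on warming, or erosion of dr.
- The fallback replaces the auxiliary with catalytic asymmetric hydrogenation. It sets out from 1 and comes back at 17.
- Isovanillin 1 is benzylated with 5 (K2CO3, DMF) to 3-(benzyloxy)-4-methoxybenzaldehyde F1.
- Stobbe condensation of this aldehyde with dimethyl succinate (t-BuOK, t-BuOH, reflux) gives the (E)-arylidene succinic half-ester F2.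
- Homogeneous hydrogenation follows with a cationic Rh(I)–Et-DuPHOS catalyst (5 bar H2, MeOH). The ligand antipode is chosen, and checked by chiral HPLC, to deliver the R acid, and the benzyl ether is untouched. The product is the (R)-benzylsuccinic half-ester F3.
- The methyl ester of its potassium salt is reduced with Ca(BH4)2 (NaBH4/CaCl2, EtOH) to the (R)-hydroxy acid F4.
- This hydroxy acid closes to 17 on acidification with aq. HCl.

**Step 11** (aldol).
- Risks: retro-aldol on work-up, proton transfer between enolate and product, or low conversion.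
- The fallback forms the same bond irreversibly by a crossed Claisen-type acylation followed by reduction. It sets out from 17 (aroyl part from 19) and comes back at 21.
- Aldehyde 19 is oxidised (NaClO2, NaH2PO4, 2-methyl-2-butene, t-BuOH/H2O) to 4-(benzyloxy)-3-methoxybenzoic acid F5.
- The acid is converted with oxalyl chloride and cat. DMF into 4-(benzyloxy)-3-methoxybenzoyl chloride F6.
- Enolate 20, made from 17 with 2.1 equiv LiHMDS at −78 °C, is C-acylated with it to the trans α-aroyl lactone F7. The acidic C3 centre of this compound equilibrates to trans.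
- Ketone reduction (Zn(BH4)2 or NaBH4, THF/MeOH, −20 °C) gives 21. Either carbinol epimer is usable.

**Step 12** (Friedel–Crafts closure).
- Risks: acid-induced loss of an O-benzyl group, dehydration to the benzylidene lactone, or slow closure to the trans-fused lactone.
- The fallback removes the lactone first and cyclises an unstrained system, as in the classical lariciresinol → isolariciresinol isomerisation. It sets out from 21 and comes back at 24.
- Aldol 21 is reduced with LiAlH4 (THF, 0 °C) to the (2R,3R)-triol F8.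
- Catalytic camphorsulfonic acid in CH2Cl2 closes the triol by O-trapping of the benzylic cation to the 2,3-trans-3,4-cis tetrahydrofuran F9.
- The ether opening is reversible while C-arylation is not. Further acid (BF3·OEt2 or HCO2H, 0 °C → rt) therefore funnels F9 into the all-trans tetralin diol 24.

**Further compounds**
F1 | step 6 | 3-(benzyloxy)-4-methoxybenzaldehyde | COc1ccc(C=O)cc1OCc1ccccc1
F2 | step 6 | (E)-4-[3-(benzyloxy)-4-methoxyphenyl]-3-(methoxycarbonyl)but-3-enoic acid | COC(=O)/C(CC(=O)O)=C/c1ccc(OC)c(OCc2ccccc2)c1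
F3 | step 6 | (3R)-4-[3-(benzyloxy)-4-methoxyphenyl]-3-(methoxycarbonyl)butanoic acid | COc1ccc(C[C@H](CC(=O)O)C(=O)OC)cc1OCc1ccccc1
F4 | step 6 | (3R)-4-[3-(benzyloxy)-4-methoxyphenyl]-3-(hydroxymethyl)butanoic acid | COc1ccc(C[C@H](CC(=O)O)CO)cc1OCc1ccccc1
F5 | step 11 | 4-(benzyloxy)-3-methoxybenzoic acid | COc1cc(C(=O)O)ccc1OCc1ccccc1
F6 | step 11 | 4-(benzyloxy)-3-methoxybenzoyl chloride | COc1cc(C(=O)Cl)ccc1OCc1ccccc1
F7 | step 11 | (3S,4R)-3-[4-(benzyloxy)-3-methoxybenzoyl]-4-[3-(benzyloxy)-4-methoxybenzyl]dihydrofuran-2(3H)-one | O=C1OC[C@H](Cc2ccc(OC)c(OCc3ccccc3)c2)[C@H]1C(=O)c1ccc(OCc2ccccc2)c(OC)c1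
F8 | step 12 | (2R,3R)-2-{[4-(benzyloxy)-3-methoxyphenyl](hydroxy)methyl}-3-[3-(benzyloxy)-4-methoxybenzyl]butane-1,4-diol | OC[C@H](Cc1ccc(OC)c(OCc2ccccc2)c1)[C@H](CO)C(O)c1ccc(OCc2ccccc2)c(OC)c1
F9 | step 12 | {(2S,3R,4R)-2-[4-(benzyloxy)-3-methoxyphenyl]-4-[3-(benzyloxy)-4-methoxybenzyl]tetrahydrofuran-3-yl}methanol | OC[C@H]1[C@@H](Cc2ccc(OC)c(OCc3ccccc3)c2)CO[C@@H]1c1ccc(OCc2ccccc2)c(OC)c1
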